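## Analysis of the target

The target is an unsymmetrical dimer of two 3-methylisochroman-1-ones (3,4-dihydroisocoumarins). Unit A carries 6-OH, 7-OMe and 8-OH, and its C4 bears an aryloxy group; unit B (primed) carries 4'-OH, 7'-OMe and 8'-OH, and its C6' oxygen is the ether oxygen bound to C4. There are four stereocentres, C3/C4 and C3'/C4', all fixed as (3R,4S,3'R,4'S). In each ring the methyl group and the C4 oxygen are trans (erythro in the open chain), and both units have the same absolute sense, so one chiral building block can serve both halves. The C4–O–C6' ether sits on a secondary benzylic carbon para to the C7 methoxy group, so it can ionize or eliminate towards an isocoumarin. The free 4'-OH next to lactone B can capture the acyl group once that lactone is opened, which gives the five-membered phthalide isomer, and the three phenols are easily oxidised. The synthesis is hard because a hindered chiral alkyl aryl ether must be made with control at C4, and because oxygens of the same kind must be told apart: O6 from O8 in ring A, and O6' (etherified) from O8' (free) in ring B. The strategy rests on the two phenols at C8 and C8': each lies ortho to a lactone carbonyl (C1, C1') and is hydrogen-bonded to it. Without them each ring has the isovanillin pattern with a single phenolic oxygen and a single C–H ortho to the carbonyl, so the differentiation problem disappears.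

## Retrosynthetic reasoning

**19 to 18.** The two O–acetyl bonds at O6 and O4' are cut. The acetates are there only to keep the phenol and the benzylic alcohol out of the oxidation that precedes; the forward step is a mild methanolysis that must leave both lactones closed.

**18 to 16 (C8–O and C8'–O).** These two bonds are cut because each oxygen is ortho to a lactone carbonyl, the only handle in the molecule that can direct a metal to one specific arene C–H. The gain is that both rings lose their second phenol, so each becomes an isovanillin-type arene with one phenolic oxygen. The forward reaction must metalate C8–H and C8'–H under carbonyl direction and oxidise both carbon–metal bonds to carbon–oxygen bonds without touching the benzylic ether.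

**16 to 15, 14 and 13 (protecting groups).** Acetates cannot be carried through the basic fragment union, so O6 travels as a methoxymethyl ether and O4' as a 4-methoxyphenyl ether. Forward, the aryl ether is cleaved oxidatively (13 to 14), the acetal is removed (14 to 15), and both hydroxyls are acetylated at once (15 to 16).

**13 to 7 and 11 (C4–O and C1–O2).** The ether is cut on its alkyl side and lactone A at its ester bond. The C4–O bond joins the two halves, so this cut is convergent. It is made on the alkyl side because C4 can be offered as the benzylic carbon of a trans-epoxide, whose opening with inversion gives exactly the erythro arrangement. The alkoxide set free at C3 then closes the six-membered lactone on the neighbouring ester. Because the benzylic oxygen is already an ether at that moment, the five-membered lactone isomer cannot form. The forward step needs attack of the phenoxide of 11 at the benzylic carbon of 7, not at the methyl-bearing carbon.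

**11 to 10, then 7 and 8.** Unit B is cut in the same way, with 4-methoxyphenol 8 as a removable stand-in for the C4' oxygen. An acyl group at that position would migrate to the neighbouring alkoxide and divert the ring closure to the five-membered lactone; an aryl ether cannot migrate. Removal of the acetal from 10 frees the single phenol of ring B.

**7 to 6.** The two C–O bonds of the epoxide are cut. One ketone-catalysed asymmetric epoxidation (Shi) of the E-alkene sets C3 and C4 of both units, since 7 is used twice.

**6 to 4 and 5; 4 to 2 and 3; 2 to 1.** The C8a–C1 bond comes from palladium-catalysed methoxycarbonylation of aryl bromide 4 with carbon monoxide 5. The C3=C4 alkene comes from E-selective olefination of aldehyde 2 with sulfone 3. Compound 2 is the protected form of the commercial bromo-isovanillin 1, whose aldehyde carbon becomes C4 and whose bromine marks C8a.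

## Alternatives that were turned down

**Alternative 1: ring A made last by aldol aromatization.**
- Disconnection: the C4a–C8a bond, which unravels ring A into the open-chain diketo-dioxinone A2. Its acyl end already carries the C4 aryloxy group, the C3 tert-butoxy group and the complete protected unit B.
- Forward key step: mild base triggers aldol attack of the dioxinone carbon (future C8a) on the C4a ketone; dehydration gives the benzodioxinone A1 with ring A aromatic.
- For: the chain fixes the oxygen pattern of ring A without arene chemistry, with O6 free and O8 tied in the acetonide. The 6-OH/8-OH distinction is therefore built in, which is stronger than the chosen route, which only avoids the problem. No metal-mediated oxidation is needed near the benzylic ether.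
- Against: in A2 the ether carbon C4 is α to a ketone and the C3 oxygen is β to it, so the base needed for the aldol can epimerise C4 and expel the β-alkoxy or the aryloxy group. Building an α-methoxy diketo chain needs Claisen-type acylations with strong base in the presence of lactone B. The sequence is long and linear, and ring B still needs its own arene synthesis.
- Comparison: in place of the built-in differentiation, the chosen route reaches its precursor in ten steps from one cheap arene, and its stereocentres are never next to a ketone.

**Alternative 2: ring B grown on the ether oxygen by pyrone–ynol ether cycloaddition.**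
- Disconnection: C4a'–C5' and C6'–C7', giving the fully substituted 2-pyrone A4 and the alkynyl ether A5 of the unit A benzylic alcohol.
- Forward key step: [4+2] cycloaddition, then decarboxylative aromatization of the bridged adduct to the benzoate A3.
- For: the C4–O bond is never made by substitution at the benzylic carbon, because the alkynyl ether is built on the preformed alcohol with retention. On the security of the C4 configuration this is stronger than the chosen route, which relies on an epoxide opening. The polarisation (nucleophilic terminal alkyne carbon, pyrone C6 activated by the ester) also predicts the right regiochemistry.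
- Against: the diene carries two donor oxygens and the dienophile is electron-rich too, so the cycloaddition is electronically mismatched and needs heat. An alkynyl ether with a hydrogen on the carbon β to oxygen (C3–H) can fragment thermally by a retro-ene path. The pyrone A4 with its erythro side chain is itself a multi-step target, and after the cycloaddition both lactones and the ring A carboxyl are still missing.
- Comparison: the chosen route accepts a substitution at C4 but makes it a base-mediated epoxide opening that cannot ionize, and it closes lactone A in the same operation.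

**Alternative 3: twofold carbonylative lactonization of a dibromide.**
- Disconnection: C8a–C1/C1–O2 and C8a'–C1'/C1'–O2', leading to the bis(aryl bromide) A7 that carries both erythro chains and the ether.
- Forward key step: twofold palladium-catalysed alkoxycarbonylation to the protected target A6.
- For: the ring-forming reaction is better precedented than a double C–H oxidation, all oxygens are in place, and no oxidant comes near the benzylic ether. On the certainty of the last bond formation it is stronger than the chosen route.
- Against: each C–Br bond is flanked on both sides (a protected oxygen and the branched side chain) on an electron-rich ring, which slows oxidative addition and acyl capture. The arenes are trioxygenated, and in ring B the two similar oxygens beside the methoxy group must be told apart (O6' etherified, O8' protected). That pattern is not available from a cheap precursor, and more protecting groups are needed.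
- Comparison: the chosen route uses the same carbonylation early on a simple monobromide, takes both rings from one commercial bromo-aldehyde with one phenol each, and pays with risk concentrated in the last C–O bond formation.

Key step: step 11

## Remarks on the chemistry

- Positions follow isochroman-1-one numbering; unprimed is unit A (C4 ether), primed is unit B (free 4'-OH).
- Sulfone 3 is taken as a commercial reagent.
- Epoxide 7 is made once and used in steps 5 and 7.
- The route is a proposal; no step has been run.

## Steps

Step 1
Reactants: 1 2-bromo-5-hydroxy-4-methoxybenzaldehyde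
Product: 2 2-bromo-4-methoxy-5-(methoxymethoxy)benzaldehyde
Conditions: MeOCH2Cl, iPr2NEt, CH2Cl2, 0 °C to rt
Reagents that add atoms: chloromethyl methyl ether, COCCl
Why: O-alkylation of the only phenol; the acetal ether is stable to the strong base, the oxidant and the phenoxide chemistry of steps 2 to 5 and 7 and is removed later without a nucleophilic base.

Step 2
Reactants: 2 2-bromo-4-methoxy-5-(methoxymethoxy)benzaldehyde; 3 5-(ethylsulfonyl)-1-phenyl-1H-tetrazole
Product: 4 1-bromo-5-methoxy-4-(methoxymethoxy)-2-[(E)-prop-1-en-1-yl]benzene
Conditions: 3, KN(SiMe3)2, DME, −60 °C to rt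
Reagents that add atoms: none
Why: Julia–Kocienski olefination; addition of the sulfonyl carbanion, Smiles rearrangement and anti elimination should give mainly the E-alkene, and the aldehyde has no α-hydrogen to interfere.

Step 3
Reactants: 4 1-bromo-5-methoxy-4-(methoxymethoxy)-2-[(E)-prop-1-en-1-yl]benzene; 5 carbon monoxide
Product: 6 methyl 5-methoxy-4-(methoxymethoxy)-2-[(E)-prop-1-en-1-yl]benzoate
Conditions: 5 (1 atm), Pd(OAc)2, Xantphos, Et3N, MeOH, 70 °C
Reagents that add atoms: methanol, CO
Why: Palladium-catalysed methoxycarbonylation of an aryl bromide (oxidative addition to zerovalent palladium, CO insertion, methanolysis of the acyl complex); CO insertion is faster than any Heck reaction with the styrene, and the wide-bite-angle ligand allows atmospheric pressure.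

Step 4
Reactants: 6 methyl 5-methoxy-4-(methoxymethoxy)-2-[(E)-prop-1-en-1-yl]benzoate
Product: 7 methyl 5-methoxy-4-(methoxymethoxy)-2-[(2R,3R)-3-methyloxiran-2-yl]benzoate
Conditions: D-fructose-derived Shi ketone (30 mol %), KHSO5 (as Oxone, 2KHSO5·KHSO4·K2SO4), K2CO3, Bu4NHSO4, MeCN–CH2(OMe)2, aq. Na2B4O7 buffer, 0 °C
Reagents that add atoms: potassium peroxymonosulfate, [K+].[O-]S(=O)(=O)OO
Why: Shi asymmetric epoxidation; the chiral dioxirane meets the E-aryl-propene (the best substrate class for this catalyst) in a spiro transition state and should deliver oxygen to the face giving the (2R,3R)-epoxide, which sets C3 and C4 of both units. The basic buffer keeps the ortho ester from opening the epoxide, and any shortfall in enantiomeric purity becomes separable diastereomers at step 7.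

Step 5
Reactants: 7 methyl 5-methoxy-4-(methoxymethoxy)-2-[(2R,3R)-3-methyloxiran-2-yl]benzoate; 8 4-methoxyphenol
Product: 10 (3R,4S)-7-methoxy-6-(methoxymethoxy)-4-(4-methoxyphenoxy)-3-methylisochroman-1-one, via hydroxy ester 9 (not isolated)
Conditions: 8 (1.5 equiv), Cs2CO3 (0.5 equiv), DMF, 90 °C
Reagents that add atoms: none
Why: Base-mediated SN2 opening of the aryl epoxide by the phenoxide at the benzylic carbon (activated by the arene and its para methoxy group) with inversion gives the (1S,2R) erythro hydroxy ester 9. Its C2 alkoxide closes the six-membered lactone on the ortho ester (6-exo-trig), with C3 untouched, so the ring is trans. An aryl ether cannot migrate, so the five-membered lactone is excluded.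

Step 6
Reactants: 10 (3R,4S)-7-methoxy-6-(methoxymethoxy)-4-(4-methoxyphenoxy)-3-methylisochroman-1-one
Product: 11 (3R,4S)-6-hydroxy-7-methoxy-4-(4-methoxyphenoxy)-3-methylisochroman-1-one
Conditions: ZnBr2, n-PrSH, CH2Cl2, 0 °C to rt
Reagents that add atoms: none
Why: Lewis-acid-assisted cleavage of the aryl methoxymethyl acetal with the thiol as a soft trap; there is no alcohol or base that could open the lactone, and the benzylic ether is deactivated by the ortho carbonyl.

Step 7
Reactants: 7 methyl 5-methoxy-4-(methoxymethoxy)-2-[(2R,3R)-3-methyloxiran-2-yl]benzoate; 11 (3R,4S)-6-hydroxy-7-methoxy-4-(4-methoxyphenoxy)-3-methylisochroman-1-one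
Product: 13 (3R,4S)-7-methoxy-6-(methoxymethoxy)-4-{[(3R,4S)-7-methoxy-4-(4-methoxyphenoxy)-3-methyl-1-oxoisochroman-6-yl]oxy}-3-methylisochroman-1-one, via hydroxy ester 12 (not isolated)
Conditions: 7 (1.3 equiv), Cs2CO3 (1 equiv), DMF, 100 °C
Reagents that add atoms: none
Why: The same epoxide opening and lactonization as in step 5, now with the single phenoxide of ring B as nucleophile: SN2 at the benzylic carbon with inversion sets C4 as S and forms the C4–O–C6' ether, and the C3 alkoxide of 12 closes lactone A. The aprotic carbonate medium leaves lactone B and the aryl ether untouched.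

Step 8
Reactants: 13 (3R,4S)-7-methoxy-6-(methoxymethoxy)-4-{[(3R,4S)-7-methoxy-4-(4-methoxyphenoxy)-3-methyl-1-oxoisochroman-6-yl]oxy}-3-methylisochroman-1-one
Product: 14 (3R,4S)-4-{[(3R,4S)-4-hydroxy-7-methoxy-3-methyl-1-oxoisochroman-6-yl]oxy}-7-methoxy-6-(methoxymethoxy)-3-methylisochroman-1-one
Conditions: (NH4)2Ce(NO3)6, MeCN–H2O (4:1), 0 °C
Reagents that add atoms: none
Why: Oxidative cleavage of a 4-methoxyphenyl ether; tetravalent cerium oxidises the only 1,4-dialkoxybenzene, water adds at its ipso carbon and the alcohol leaves with its own oxygen and configuration. The two lactone-bearing rings are deactivated by their carbonyl groups, and the short cold reaction should spare the acetal.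

Step 9
Reactants: 14 (3R,4S)-4-{[(3R,4S)-4-hydroxy-7-methoxy-3-methyl-1-oxoisochroman-6-yl]oxy}-7-methoxy-6-(methoxymethoxy)-3-methylisochroman-1-one
Product: 15 (3R,4S)-6-hydroxy-4-{[(3R,4S)-4-hydroxy-7-methoxy-3-methyl-1-oxoisochroman-6-yl]oxy}-7-methoxy-3-methylisochroman-1-one
Conditions: ZnBr2, n-PrSH, CH2Cl2, 0 °C
Reagents that add atoms: none
Why: The same acetal cleavage as in step 6. It is done after step 8 so that no free phenol meets the cerium oxidant, and without alcohol solvent so that lactone B, now next to a free hydroxyl, is not opened.

Step 10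
Reactants: 15 (3R,4S)-6-hydroxy-4-{[(3R,4S)-4-hydroxy-7-methoxy-3-methyl-1-oxoisochroman-6-yl]oxy}-7-methoxy-3-methylisochroman-1-one
Product: 16 (3R,4S)-4-{[(3R,4S)-4-(acetyloxy)-7-methoxy-3-methyl-1-oxoisochroman-6-yl]oxy}-7-methoxy-3-methyl-1-oxoisochroman-6-yl acetate
Conditions: Ac2O, pyridine, DMAP (cat.), CH2Cl2, rt
Reagents that add atoms: acetic anhydride, CC(=O)OC(C)=O
Why: Nucleophile-catalysed acylation of the phenol and the secondary benzylic alcohol in one operation; the acetates lower the electron density of ring A and turn the 4'-oxygen into a poor leaving group for the acidic oxidation that follows.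

Step 11
Reactants: 16 (3R,4S)-4-{[(3R,4S)-4-(acetyloxy)-7-methoxy-3-methyl-1-oxoisochroman-6-yl]oxy}-7-methoxy-3-methyl-1-oxoisochroman-6-yl acetate
Product: 18 (3R,4S)-4-{[(3R,4S)-4-(acetyloxy)-8-hydroxy-7-methoxy-3-methyl-1-oxoisochroman-6-yl]oxy}-8-hydroxy-7-methoxy-3-methyl-1-oxoisochroman-6-yl acetate, via bis(trifluoroacetate) 17 (not isolated)
Conditions: [RuCl2(p-cymene)]2 (5 mol %), K2S2O8, CF3CO2H–(CF3CO)2O (4:1), 70 °C; then H2O–THF, rt
Reagents that add atoms: trifluoroacetic acid, OC(=O)C(F)(F)F
Why: The lactone carbonyl oxygen of each unit binds the divalent ruthenium trifluoroacetate formed in the medium and, held syn-coplanar to C8–H (C8'–H) by the ring, guides carboxylate-assisted concerted metalation–deprotonation to a five-membered ruthenacycle. Persulfate oxidises this to a tetravalent ruthenium aryl, which forms the C8–O (C8'–O) bond by reductive elimination with trifluoroacetate; the aryl trifluoroacetates of 17 are hydrolysed on aqueous work-up. The closest known reaction type is the ester-directed (and cyclic-ketone-directed) ortho-hydroxylation of benzoates with this catalyst and oxidant in the same acid medium. No ring is closed and no stereocentre is created. Site selectivity is needed and is fixed by the substrate: each arene has one C–H ortho to its carbonyl, and the other ring C–H (C5, C5') lies between two substituents and out of reach of the lactone oxygen. Chemoselectivity is needed against arene oxidation and against ionization at C4 and C4': both rings are deactivated by the carbonyl, O6 is acylated, and each new oxygen stays acylated until work-up. The benzylic C–O bonds are flanked by the ortho carbonyl and by the acyloxy-bearing C3, which disfavour a cation, and acetate is a poor leaving group; the temperature is kept at the low end of what metalation needs.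

Step 12
Reactants: 18 (3R,4S)-4-{[(3R,4S)-4-(acetyloxy)-8-hydroxy-7-methoxy-3-methyl-1-oxoisochroman-6-yl]oxy}-8-hydroxy-7-methoxy-3-methyl-1-oxoisochroman-6-yl acetate
Product: 19 (3R,4S)-6,8-dihydroxy-4-{[(3R,4S)-4,8-dihydroxy-7-methoxy-3-methyl-1-oxoisochroman-6-yl]oxy}-7-methoxy-3-methylisochroman-1-one
Conditions: K2CO3 (0.5 equiv), MeOH, 0 °C to rt; then pH 5 buffer
Reagents that add atoms: none
Why: Base-catalysed transesterification of the aryl and the secondary acetate to methyl acetate. Under these conditions the 8- and 8'-phenols are present as phenoxides conjugated to the lactone carbonyls, which makes both lactones poor electrophiles for methoxide, and direct acyl transfer to the 4'-oxygen would need a strained bridged intermediate.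

## Compound list

1 | 2-bromo-5-hydroxy-4-methoxybenzaldehyde | COc1cc(Br)c(C=O)cc1O | starting material
2 | 2-bromo-4-methoxy-5-(methoxymethoxy)benzaldehyde | COCOc1cc(C=O)c(Br)cc1OC | intermediate
3 | 5-(ethylsulfonyl)-1-phenyl-1H-tetrazole | CCS(=O)(=O)c1nnnn1-c1ccccc1 | starting material
4 | 1-bromo-5-methoxy-4-(methoxymethoxy)-2-[(E)-prop-1-en-1-yl]benzene | C/C=C/c1cc(OCOC)c(OC)cc1Br | intermediate
5 | carbon monoxide | [C-]#[O+] | starting material
6 | methyl 5-methoxy-4-(methoxymethoxy)-2-[(E)-prop-1-en-1-yl]benzoate | C/C=C/c1cc(OCOC)c(OC)cc1C(=O)OC | intermediate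
7 | methyl 5-methoxy-4-(methoxymethoxy)-2-[(2R,3R)-3-methyloxiran-2-yl]benzoate | C[C@H]1O[C@@H]1c1cc(OCOC)c(OC)cc1C(=O)OC | intermediate
8 | 4-methoxyphenol | COc1ccc(O)cc1 | starting material
9 | methyl 2-[(1S,2R)-2-hydroxy-1-(4-methoxyphenoxy)propyl]-5-methoxy-4-(methoxymethoxy)benzoate | C[C@@H](O)[C@@H](Oc1ccc(OC)cc1)c1cc(OCOC)c(OC)cc1C(=O)OC | intermediate (not isolated)
10 | (3R,4S)-7-methoxy-6-(methoxymethoxy)-4-(4-methoxyphenoxy)-3-methylisochroman-1-one | COCOc1cc2c(cc1OC)C(=O)O[C@H](C)[C@H]2Oc1ccc(OC)cc1 | intermediate
11 | (3R,4S)-6-hydroxy-7-methoxy-4-(4-methoxyphenoxy)-3-methylisochroman-1-one | Oc1cc2c(cc1OC)C(=O)O[C@H](C)[C@H]2Oc1ccc(OC)cc1 | intermediate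
12 | methyl 2-[(1S,2R)-2-hydroxy-1-{[(3R,4S)-7-methoxy-4-(4-methoxyphenoxy)-3-methyl-1-oxoisochroman-6-yl]oxy}propyl]-5-methoxy-4-(methoxymethoxy)benzoate | C[C@@H](O)[C@@H](Oc1cc2c(cc1OC)C(=O)O[C@H](C)[C@H]2Oc1ccc(OC)cc1)c1cc(OCOC)c(OC)cc1C(=O)OC | intermediate (not isolated)
13 | (3R,4S)-7-methoxy-6-(methoxymethoxy)-4-{[(3R,4S)-7-methoxy-4-(4-methoxyphenoxy)-3-methyl-1-oxoisochroman-6-yl]oxy}-3-methylisochroman-1-one | COc1c(OCOC)cc2c(c1)C(=O)O[C@H](C)[C@H]2Oc1cc2c(cc1OC)C(=O)O[C@H](C)[C@H]2Oc1ccc(OC)cc1 | intermediate
14 | (3R,4S)-4-{[(3R,4S)-4-hydroxy-7-methoxy-3-methyl-1-oxoisochroman-6-yl]oxy}-7-methoxy-6-(methoxymethoxy)-3-methylisochroman-1-one | COc1c(OCOC)cc2c(c1)C(=O)O[C@H](C)[C@H]2Oc1cc2c(cc1OC)C(=O)O[C@H](C)[C@H]2O | intermediate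
15 | (3R,4S)-6-hydroxy-4-{[(3R,4S)-4-hydroxy-7-methoxy-3-methyl-1-oxoisochroman-6-yl]oxy}-7-methoxy-3-methylisochroman-1-one | COc1c(O)cc2c(c1)C(=O)O[C@H](C)[C@H]2Oc1cc2c(cc1OC)C(=O)O[C@H](C)[C@H]2O | intermediate
16 | (3R,4S)-4-{[(3R,4S)-4-(acetyloxy)-7-methoxy-3-methyl-1-oxoisochroman-6-yl]oxy}-7-methoxy-3-methyl-1-oxoisochroman-6-yl acetate (8,8'-dideoxy diacetate) | COc1c(OC(C)=O)cc2c(c1)C(=O)O[C@H](C)[C@H]2Oc1cc2c(cc1OC)C(=O)O[C@H](C)[C@H]2OC(C)=O | intermediate
17 | 8,8'-bis(trifluoroacetoxy) derivative of 16 | COc1c(OC(C)=O)cc2c(c1OC(=O)C(F)(F)F)C(=O)O[C@H](C)[C@H]2Oc1cc2c(c(OC(=O)C(F)(F)F)c1OC)C(=O)O[C@H](C)[C@H]2OC(C)=O | intermediate (not isolated)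
18 | (3R,4S)-4-{[(3R,4S)-4-(acetyloxy)-8-hydroxy-7-methoxy-3-methyl-1-oxoisochroman-6-yl]oxy}-8-hydroxy-7-methoxy-3-methyl-1-oxoisochroman-6-yl acetate (6,4'-di-O-acetyl target) | COc1c(OC(C)=O)cc2c(c1O)C(=O)O[C@H](C)[C@H]2Oc1cc2c(c(O)c1OC)C(=O)O[C@H](C)[C@H]2OC(C)=O | intermediate
19 | (3R,4S)-6,8-dihydroxy-4-{[(3R,4S)-4,8-dihydroxy-7-methoxy-3-methyl-1-oxoisochroman-6-yl]oxy}-7-methoxy-3-methylisochroman-1-one | COc1c(O)cc2c(c1O)C(=O)O[C@H](C)[C@H]2Oc1cc2c(c(O)c1OC)C(=O)O[C@H](C)[C@H]2O | target

## Step count and least certain steps

Total: 12 steps. Longest linear sequence: 12 steps (1 to 19); epoxide 7 is made once and used in steps 5 and 7.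

**Step 11 (key step).** The most likely failure is acid-promoted ionization of the benzylic C4–O bond (loss of the ring B unit) or of the C4'-acetate before the slow metalation of the hindered C8–H bonds, which lie between the carbonyl and a methoxy group, is complete. A second failure is stalling after the first hydroxylation. Fallback: a neutral two-stage oxygenation that sets out from 16 and returns at 18. Ester-directed ortho C–H borylation (B2pin2, [Ir(OMe)(cod)]2, P[3,5-(CF3)2C6H3]3, octane, 80 °C) would give the 8,8'-bis(pinacolboronate) F1. Every other arene C–H is blocked on both sides, so only the carbonyl-directed positions can react. Oxidation of F1 with KHSO5 in aqueous acetone at rt would then give 18 without strong acid.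

**Step 7.** The most likely failure is attack of the hindered, weakly nucleophilic phenoxide at the methyl-bearing epoxide carbon, which after ring closure drains into the five-membered lactone, or a reaction so slow that 7 decomposes. Step 5 is the same reaction with an easier nucleophile and serves as its rehearsal. Fallback: take the ester out of the electrophile, setting out from 4 and 11 and returning at 13. Shi epoxidation of bromoalkene 4 would give (2R,3R)-2-[2-bromo-4-methoxy-5-(methoxymethoxy)phenyl]-3-methyloxirane F2, whose more electron-rich, less hindered benzylic carbon favours the desired opening. Reaction with 11 (Cs2CO3, DMF) would give the bromo alcohol F3, in which a misdirected adduct can no longer cyclise. Lactone A would then be closed by palladium-catalysed intramolecular alkoxycarbonylation (5, Pd(OAc)2, Xantphos, Et3N, toluene, 90 °C) to give 13.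

**Step 12.** The most likely failure is methoxide opening of lactone B followed by reclosure through the free 4'-oxygen to the five-membered lactone, before the hindered secondary acetate has been cleaved. Fallback: replace solvolytic by reductive deprotection, setting out from 15 and returning at 19. Acylation of 15 with Cl3CCH2OCOCl and pyridine would give the bis(2,2,2-trichloroethyl carbonate) F4. The hydroxylation of step 11 would lead through the bis(trifluoroacetate) F5 (not isolated) to the 8,8'-dihydroxy bis-carbonate F6. Zn in AcOH–THF would then remove both carbonates by reductive fragmentation, giving 19 with no alkoxide present.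

**Step 2.** The most likely failure is incomplete E selectivity; Z-alkene would be carried into a cis-epoxide and then into cis-lactone diastereomers that are hard to remove. Fallback: an addition–elimination sequence that sets out from 2 and returns at 4. EtMgBr in THF would give 1-[2-bromo-4-methoxy-5-(methoxymethoxy)phenyl]propan-1-ol F7. Mesylation (MeSO2Cl, Et3N) to the methanesulfonate F8 (not isolated) and elimination with DBU in warm toluene would give the conjugated E-alkene 4 through an anti-periplanar transition state that keeps methyl and aryl apart.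

## Further compounds

F1 | step 11 | 8,8'-bis(4,4,5,5-tetramethyl-1,3,2-dioxaborolan-2-yl) derivative of 16 | COc1c(OC(C)=O)cc2c(c1B3OC(C)(C)C(C)(C)O3)C(=O)O[C@H](C)[C@H]2Oc1cc2c(c(B3OC(C)(C)C(C)(C)O3)c1OC)C(=O)O[C@H](C)[C@H]2OC(C)=O
F2 | step 7 | (2R,3R)-2-[2-bromo-4-methoxy-5-(methoxymethoxy)phenyl]-3-methyloxirane | C[C@H]1O[C@@H]1c1cc(OCOC)c(OC)cc1Br
F3 | step 7 | (3R,4S)-6-{(1S,2R)-1-[2-bromo-4-methoxy-5-(methoxymethoxy)phenyl]-2-hydroxypropoxy}-7-methoxy-4-(4-methoxyphenoxy)-3-methylisochroman-1-one | C[C@@H](O)[C@@H](Oc1cc2c(cc1OC)C(=O)O[C@H](C)[C@H]2Oc1ccc(OC)cc1)c1cc(OCOC)c(OC)cc1Br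
F4 | step 12 | 6,4'-bis-O-(2,2,2-trichloroethoxycarbonyl) derivative of 15 | COc1c(OC(=O)OCC(Cl)(Cl)Cl)cc2c(c1)C(=O)O[C@H](C)[C@H]2Oc1cc2c(cc1OC)C(=O)O[C@H](C)[C@H]2OC(=O)OCC(Cl)(Cl)Cl
F5 | step 12 | 8,8'-bis(trifluoroacetoxy) derivative of F4 | COc1c(OC(=O)OCC(Cl)(Cl)Cl)cc2c(c1OC(=O)C(F)(F)F)C(=O)O[C@H](C)[C@H]2Oc1cc2c(c(OC(=O)C(F)(F)F)c1OC)C(=O)O[C@H](C)[C@H]2OC(=O)OCC(Cl)(Cl)Cl
F6 | step 12 | 6,4'-bis-O-(2,2,2-trichloroethoxycarbonyl) derivative of 19 | COc1c(OC(=O)OCC(Cl)(Cl)Cl)cc2c(c1O)C(=O)O[C@H](C)[C@H]2Oc1cc2c(c(O)c1OC)C(=O)O[C@H](C)[C@H]2OC(=O)OCC(Cl)(Cl)Cl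
F7 | step 2 | 1-[2-bromo-4-methoxy-5-(methoxymethoxy)phenyl]propan-1-ol (racemic) | CCC(O)c1cc(OCOC)c(OC)cc1Br
F8 | step 2 | 1-[2-bromo-4-methoxy-5-(methoxymethoxy)phenyl]propyl methanesulfonate (racemic) | CCC(OS(C)(=O)=O)c1cc(OCOC)c(OC)cc1Br
A1 | alternative 1 | ring A benzodioxinone (O6 free, O8 and carboxyl tied as the acetonide) carrying the protected unit B | CC1(C)OC(=O)c2c(O1)c(OC)c(O)cc2[C@H](Oc3cc4c(c(OCOC)c3OC)C(=O)O[C@H](C)[C@H]4O[Si](C)(C)C(C)(C)C)[C@@H](C)OC(C)(C)C
A2 | alternative 1 | open-chain 7-methoxy diketo-dioxinone with the 2-aryloxy-3-tert-butoxybutanoyl terminus | CC1(C)OC(=O)C=C(O1)C(OC)C(=O)CC(=O)[C@H](Oc3cc4c(c(OCOC)c3OC)C(=O)O[C@H](C)[C@H]4O[Si](C)(C)C(C)(C)C)[C@@H](C)OC(C)(C)C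
A3 | alternative 2 | ring B methyl benzoate bearing the C6' ether to the acyclic unit A fragment | COC(=O)c1c(OCOC)c(OC)c(O[C@@H](c2cc(OCOC)c(OC)c(OCOC)c2)[C@@H](C)OCOC)cc1[C@H](O[Si](C)(C)C(C)(C)C)[C@@H](C)OCOC
A4 | alternative 2 | methyl 3-methoxy-4-(methoxymethoxy)-2-oxo-2H-pyran-5-carboxylate with the erythro 1-silyloxy-2-(methoxymethoxy)propyl chain at C6 | COC(=O)C1=C(OC(=O)C(OC)=C1OCOC)[C@H](O[Si](C)(C)C(C)(C)C)[C@@H](C)OCOC
A5 | alternative 2 | ethynyl ether of the erythro unit A benzylic alcohol (3,5-bis(methoxymethoxy)-4-methoxyphenyl) | C#CO[C@@H](c1cc(OCOC)c(OC)c(OCOC)c1)[C@@H](C)OCOC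
A6 | alternative 3 | protected target (6,8,8'-tri-O-methoxymethyl, 4'-O-tert-butyldimethylsilyl bis-lactone) | COc1c(OCOC)cc2c(c1OCOC)C(=O)O[C@H](C)[C@H]2Oc1cc2c(c(OCOC)c1OC)C(=O)O[C@H](C)[C@H]2O[Si](C)(C)C(C)(C)C
A7 | alternative 3 | bis(aryl bromide) with both erythro side chains and the C4–O–C6' ether | C[C@@H](O)[C@@H](Oc1cc([C@H](O[Si](C)(C)C(C)(C)C)[C@@H](C)O)c(Br)c(OCOC)c1OC)c1cc(OCOC)c(OC)c(OCOC)c1Br
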